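The meeting began from an invariant: the chair held that, at fixed equivalents, the part of the electrophile reacted follows the product of starting concentration and time, both steps that use electrophile joining two partners.

- Wednesday's: electrophile 0.78 M; nucleophile 2 equiv; free base 3 equiv; run made earlier
- flask: electrophile 0.56 M; nucleophile 2.00 equiv; free base 3.00 equiv; time 40 min

Wednesday's run (percent of the electrophile charged)

| time / min | electrophile / % | target / % |
|---|---|---|
| 5.00 | 65.6 | 21.6 |
| 15.0 | 28.7 | 28.4 |
| 25.0 | 14.4 | 29.4 |
| 40.0 | 5.4 | 28.4 |

(scatter of a reading: 0.5 percentage points)

- a species is counted by the electrophile in it: one side product counts as two
- steps under discussion: electrophile + nucleophile -> acid set free + target; nucleophile + acid set free <-> protonated nucleophile; acid set free + free base <-> salt of the base; electrophile + target -> side product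
- the earlier runs do not show how much of nucleophile is bound; that part of a forecast is a guess
- no earlier run changes the charge of free base; that part of a forecast is a guess

- part of the electrophile that has reacted at 40 min
- share of the unused nucleophile that is free and not bound as protonated nucleophile, at 40 min

The flask has Wednesday's equivalents at 0.56 M against 0.78 M, so the chair read its 40 min as 28.7 min of Wednesday's run. This is the matched time τ: the flask's time multiplied by its starting concentration and divided by Wednesday's. One member then reckoned for herself, taking the logarithm of the electrophile as straight between the readings at 25.0 min and 40.0 min. At τ she found 11.3% still there, so 88.7% reacted, on readings that scatter by 0.5 percentage points. Another member objected that Wednesday's run does not show the bound nucleophile, so the share asked for could not be read from it and stayed a guess. The forecast, tabled next, stood at 88.6% reacted and 60% free, on the ground that “the acid sharing depends only on ratios”.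

The flask gave 89.4% reacted and 58.8% free.

    electrophile + nucleophile → acid set free + target (k = 8.70 × 10⁻⁴ /M/s)
    nucleophile + acid set free ⇌ protonated nucleophile, settled at all times (K = 7500 /M)
    acid set free + free base ⇌ salt of the base (K = 44000 /M, k = 0.0290 /M/s)
    electrophile + target → side product (k = 0.00270 /M/s)

Against the 88.7% from τ, the flask stands at 89.4%. With the amounts held, the part reacted would have moved by 5 points at 32.4 min or at 52.9 min. The neighbouring flask keeps the equivalents and the time but is charged 0.14 M of electrophile, so its τ is 7.18 min, between Wednesday's readings at 5.00 min and 15.0 min. The same straight logarithm there puts the electrophile left at 54.8%. The neighbouring flask ends with 54.2% of its electrophile left.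

All runs are simulated for an exercise, noise included.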